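**Retrosynthetic overview**
1. Target 21 is a 2,3-trans, 3,4-trans, 4,5-cis oxolane (numbered O1, C2–C5); it comes from 20 by global desilylation.
2. Key disconnection: the aryl–C2 bond together with O1–C2. Lithiated 4-bromo-2,6-dimethoxyphenol (free phenoxide) is joined to lactol 15 (masked C2 aldehyde), and the oxolane ring is closed again in the same flask by addition of the C5 hydroxyl to a p-quinone methide.
3. Enabling feature: the 4-hydroxyl of the aryl ring on C2 is para to, and conjugated with, the benzylic C2–O1 bond of the oxolane, so C2 is a latent quinone methide carbon and O1–C2 can form reversibly and stereoconvergently. The same oxygen on the C5 aryl ring stays silylated, so C5–O1 stays fixed.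
4. Lactol 15 comes from γ-lactone 14, made by trans C3-alkylation of lactone 12, which is the lactonised anti-aldol adduct of succinate imide 6 and silylated syringaldehyde 2 (sets C4 and C5).
5. Ring order: γ-lactone (step 6), reduced to the lactol (step 8), then opened and closed again as the oxolane of the target (step 9).

Key step: step 9

Remark: the oxolane numbering O1, C2 (the aryl-bearing carbon made in step 9), C3, C4, C5 is used for all cyclic compounds; ArSi = 3,5-dimethoxy-4-(triisopropylsilyloxy)phenyl; compounds 1, 3, 4 and 16 are taken as commercial.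

**Route**

Step 1
Reactants: 1 syringaldehyde (4-hydroxy-3,5-dimethoxybenzaldehyde)
Product: 2 3,5-dimethoxy-4-(triisopropylsilyloxy)benzaldehyde
Conditions: i-Pr3SiCl, imidazole, DMF, rt → 40 °C
Reagents that add atoms: chlorotriisopropylsilane, CC(C)[Si](Cl)(C(C)C)C(C)C
Why: Silyl ether formation on the phenol should give a bulky aryl silyl ether that survives all later steps and keeps the para-oxygen of this ring a poor donor.

Step 2
Reactants: 3 mono-tert-butyl succinate (4-tert-butoxy-4-oxobutanoic acid); 4 (R)-4-benzyloxazolidin-2-one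
Product: 6 tert-butyl 4-[(4R)-4-benzyl-2-oxooxazolidin-3-yl]-4-oxobutanoate, via mixed anhydride 5 (not isolated)
Conditions: 3, t-BuCOCl, Et3N, THF, −20 °C; then 4, LiCl, −20 °C → rt
Reagents that add atoms: none
Why: N-acylation of the oxazolidinone through the mixed pivalic anhydride should proceed at the less hindered succinyl carbonyl and forms no stereocentre.

Step 3
Reactants: 6 tert-butyl 4-[(4R)-4-benzyl-2-oxooxazolidin-3-yl]-4-oxobutanoate; 2 3,5-dimethoxy-4-(triisopropylsilyloxy)benzaldehyde
Product: 8 tert-butyl (3S,4R)-3-{[(4R)-4-benzyl-2-oxooxazolidin-3-yl]carbonyl}-4-(ArSi)-4-hydroxybutanoate, via silyl ether 7 (not isolated)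
Conditions: MgCl2 (20 mol %), Et3N, Me3SiCl, EtOAc, rt; then 1 M HCl, THF, 0 °C
Reagents that add atoms: none
Why: In this Evans-type magnesium chloride-catalysed direct anti-aldol reaction the chelated (Z)-magnesium enolate should add through a boat transition state on the face opposite the benzyl group of the (R)-auxiliary, setting C3 (S) and C4 (R) anti to each other (the later C4/C5 cis pair), with silylation of the aldolate driving the equilibrium.

Step 4
Reactants: 8 tert-butyl (3S,4R)-3-{[(4R)-4-benzyl-2-oxooxazolidin-3-yl]carbonyl}-4-(ArSi)-4-hydroxybutanoate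
Product: 9 tert-butyl (3R,4R)-4-(ArSi)-4-hydroxy-3-(hydroxymethyl)butanoate
Conditions: LiBH4, H2O (1 equiv), Et2O/THF, 0 °C
Reagents that add atoms: none
Why: Reductive removal of the oxazolidinone auxiliary should reduce the activated imide carbonyl in preference to the tert-butyl ester and touches no stereocentre.

Step 5
Reactants: 9 tert-butyl (3R,4R)-4-(ArSi)-4-hydroxy-3-(hydroxymethyl)butanoate
Product: 10 tert-butyl (3R,4R)-3-[(tert-butyldiphenylsilyloxy)methyl]-4-(ArSi)-4-hydroxybutanoate
Conditions: t-BuPh2SiCl (1.05 equiv), imidazole, CH2Cl2, 0 °C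
Reagents that add atoms: tert-butylchlorodiphenylsilane, CC(C)(C)[Si](Cl)(c1ccccc1)c1ccccc1
Why: Silyl ether formation should be selective for the primary over the hindered secondary benzylic hydroxyl, which leaves only the benzylic oxygen free for ring formation.

Step 6
Reactants: 10 tert-butyl (3R,4R)-3-[(tert-butyldiphenylsilyloxy)methyl]-4-(ArSi)-4-hydroxybutanoate
Product: 12 (4R,5R)-4-[(tert-butyldiphenylsilyloxy)methyl]-5-(ArSi)oxolan-2-one (4,5-cis), via hydroxy acid 11 (not isolated)
Conditions: CF3CO2H, CH2Cl2, 0 °C → rt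
Reagents that add atoms: none
Why: Acidolysis of the tert-butyl ester followed by spontaneous γ-lactonisation (acyl substitution, C5–O bond untouched) should carry the anti-aldol configuration into the cis-4,5-disubstituted lactone.

Step 7
Reactants: 12 (4R,5R)-4-[(tert-butyldiphenylsilyloxy)methyl]-5-(ArSi)oxolan-2-one
Product: 14 (3R,4R,5R)-4-[(tert-butyldiphenylsilyloxy)methyl]-5-(ArSi)-3-[(triisopropylsilyloxy)methyl]oxolan-2-one, via lithium enolate 13 (not isolated)
Conditions: LiN(i-Pr)2 (1.05 equiv), THF, −78 °C; then i-Pr3SiOCH2Cl, −78 → −40 °C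
Reagents that add atoms: (triisopropylsiloxy)methyl chloride, ClCO[Si](C(C)C)(C(C)C)C(C)C
Why: C-alkylation of the lactone enolate with an α-chloro ether should occur anti to the C4 substituent and the cis C5 aryl group, setting C3 (R) trans to C4.

Step 8
Reactants: 14 (3R,4R,5R)-4-[(tert-butyldiphenylsilyloxy)methyl]-5-(ArSi)-3-[(triisopropylsilyloxy)methyl]oxolan-2-one
Product: 15 (3R,4R,5R)-4-[(tert-butyldiphenylsilyloxy)methyl]-5-(ArSi)-3-[(triisopropylsilyloxy)methyl]oxolan-2-ol (both anomers)
Conditions: i-Bu2AlH (1.2 equiv), CH2Cl2, −78 °C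
Reagents that add atoms: none
Why: Partial reduction of the γ-lactone should stop at the lactol because the tetrahedral aluminium alkoxide is stable at −78 °C, and the anomeric mixture is of no consequence.

Step 9
Reactants: 15 (3R,4R,5R)-4-[(tert-butyldiphenylsilyloxy)methyl]-5-(ArSi)-3-[(triisopropylsilyloxy)methyl]oxolan-2-ol; 16 4-bromo-2,6-dimethoxyphenol
Product: 20 4-[(2S,3R,4R,5R)-4-[(tert-butyldiphenylsilyloxy)methyl]-5-(ArSi)-3-[(triisopropylsilyloxy)methyl]oxolan-2-yl]-2,6-dimethoxyphenol, via aryllithium 17 (not isolated), via diol 18 (not isolated), via quinone methide 19 (not isolated)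
Conditions: 16 (2.5 equiv), n-BuLi (1 equiv per 16) then t-BuLi (2 equiv per 16), THF, −78 °C; add 15, −78 → −20 °C; then CF3CO2H (slight excess over total base), THF/CH2Cl2, −20 °C → rt
Reagents that add atoms: none
Why: Aryllithium 17, whose C–Li bond sits para to the phenoxide and so fixes the site of coupling, should add 1,2 to the open hydroxy-aldehyde form of lactol 15 and form the aryl–C2 bond as the carbinol mixture 18, a known addition of organolithium reagents to lactols. On acidification only the new 4-hydroxybenzylic alcohol should ionise, losing water to p-quinone methide 19, which the C5 hydroxyl captures by 5-exo-trig oxa-1,6-addition that closes the oxolane ring at O1–C2 and restores the aromatic ring. The closest known reaction types are the acid-mediated cyclodehydration of 1,4-diaryl-1,4-diols and the quinone methide cycloetherifications of lignan chemistry. The new stereocentre C2 is set in the ring closure and not in the addition: both carbinol epimers converge on planar 19, closure should place the aryl group trans to the C3 silyloxymethyl group (both pseudo-equatorial in the envelope transition state), and since the 4-hydroxybenzyl ether can re-ionise under the same acid the 2,3-trans isomer should also be the thermodynamic product. The step needs ionisation at C2 only and ring closure by the C5 oxygen only. The first is secured because a free para-hydroxyl is present on the new ring alone, the para-oxygen of the C5 aryl ring being silylated and twisted out of conjugation by its two methoxy neighbours so that the 4,5-cis relationship is kept, and the second by the silyl ethers on both primary hydroxyls.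

Step 10
Reactants: 20 4-[(2S,3R,4R,5R)-4-[(tert-butyldiphenylsilyloxy)methyl]-5-(ArSi)-3-[(triisopropylsilyloxy)methyl]oxolan-2-yl]-2,6-dimethoxyphenol
Product: 21 [(2S,3R,4R,5R)-2,5-bis(4-hydroxy-3,5-dimethoxyphenyl)oxolane-3,4-diyl]dimethanol (target)
Conditions: Bu4NF, AcOH, THF, 0 °C → rt
Reagents that add atoms: none
Why: Fluoride-mediated cleavage of the aryl and the two primary silyl ethers under acetic acid buffering should free all three hydroxyls without base- or acid-induced opening of the benzylic ether bonds, so no stereocentre is touched.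

**Compound list**
1 | syringaldehyde (4-hydroxy-3,5-dimethoxybenzaldehyde) | COc1cc(C=O)cc(OC)c1O | starting material
2 | 3,5-dimethoxy-4-(triisopropylsilyloxy)benzaldehyde | COc1cc(C=O)cc(OC)c1O[Si](C(C)C)(C(C)C)C(C)C | intermediate
3 | mono-tert-butyl succinate (4-tert-butoxy-4-oxobutanoic acid) | OC(=O)CCC(=O)OC(C)(C)C | starting material
4 | (R)-4-benzyloxazolidin-2-one | O=C1N[C@H](Cc2ccccc2)CO1 | starting material
5 | mixed anhydride of mono-tert-butyl succinate and pivalic acid (not isolated) | CC(C)(C)OC(=O)CCC(=O)OC(=O)C(C)(C)C | intermediate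
6 | tert-butyl 4-[(4R)-4-benzyl-2-oxooxazolidin-3-yl]-4-oxobutanoate | CC(C)(C)OC(=O)CCC(=O)N1C(=O)OC[C@H]1Cc1ccccc1 | intermediate
7 | O-trimethylsilyl ether of aldol adduct 8 (not isolated) | C[Si](C)(C)O[C@@H](c1cc(OC)c(O[Si](C(C)C)(C(C)C)C(C)C)c(OC)c1)[C@@H](C(=O)N1C(=O)OC[C@H]1Cc1ccccc1)CC(=O)OC(C)(C)C | intermediate
8 | tert-butyl (3S,4R)-3-{[(4R)-4-benzyl-2-oxooxazolidin-3-yl]carbonyl}-4-[3,5-dimethoxy-4-(triisopropylsilyloxy)phenyl]-4-hydroxybutanoate (anti-aldol adduct) | O[C@@H](c1cc(OC)c(O[Si](C(C)C)(C(C)C)C(C)C)c(OC)c1)[C@@H](C(=O)N1C(=O)OC[C@H]1Cc1ccccc1)CC(=O)OC(C)(C)C | intermediate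
9 | tert-butyl (3R,4R)-4-[3,5-dimethoxy-4-(triisopropylsilyloxy)phenyl]-4-hydroxy-3-(hydroxymethyl)butanoate | O[C@@H](c1cc(OC)c(O[Si](C(C)C)(C(C)C)C(C)C)c(OC)c1)[C@@H](CO)CC(=O)OC(C)(C)C | intermediate
10 | tert-butyl (3R,4R)-3-[(tert-butyldiphenylsilyloxy)methyl]-4-[3,5-dimethoxy-4-(triisopropylsilyloxy)phenyl]-4-hydroxybutanoate | O[C@@H](c1cc(OC)c(O[Si](C(C)C)(C(C)C)C(C)C)c(OC)c1)[C@@H](CO[Si](c1ccccc1)(c1ccccc1)C(C)(C)C)CC(=O)OC(C)(C)C | intermediate
11 | (3R,4R)-3-[(tert-butyldiphenylsilyloxy)methyl]-4-[3,5-dimethoxy-4-(triisopropylsilyloxy)phenyl]-4-hydroxybutanoic acid (not isolated) | O[C@@H](c1cc(OC)c(O[Si](C(C)C)(C(C)C)C(C)C)c(OC)c1)[C@@H](CO[Si](c1ccccc1)(c1ccccc1)C(C)(C)C)CC(=O)O | intermediate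
12 | (4R,5R)-4-[(tert-butyldiphenylsilyloxy)methyl]-5-[3,5-dimethoxy-4-(triisopropylsilyloxy)phenyl]oxolan-2-one (4,5-cis) | O1[C@@H](c2cc(OC)c(O[Si](C(C)C)(C(C)C)C(C)C)c(OC)c2)[C@@H](CO[Si](c2ccccc2)(c2ccccc2)C(C)(C)C)CC1=O | intermediate
13 | lithium enolate of lactone 12 (not isolated) | O1[C@@H](c2cc(OC)c(O[Si](C(C)C)(C(C)C)C(C)C)c(OC)c2)[C@@H](CO[Si](c2ccccc2)(c2ccccc2)C(C)(C)C)C=C1O[Li] | intermediate
14 | (3R,4R,5R)-4-[(tert-butyldiphenylsilyloxy)methyl]-5-[3,5-dimethoxy-4-(triisopropylsilyloxy)phenyl]-3-[(triisopropylsilyloxy)methyl]oxolan-2-one (3,4-trans, 4,5-cis) | O1[C@@H](c2cc(OC)c(O[Si](C(C)C)(C(C)C)C(C)C)c(OC)c2)[C@@H](CO[Si](c2ccccc2)(c2ccccc2)C(C)(C)C)[C@H](CO[Si](C(C)C)(C(C)C)C(C)C)C1=O | intermediate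
15 | (3R,4R,5R)-4-[(tert-butyldiphenylsilyloxy)methyl]-5-[3,5-dimethoxy-4-(triisopropylsilyloxy)phenyl]-3-[(triisopropylsilyloxy)methyl]oxolan-2-ol (lactol, both anomers) | O1[C@@H](c2cc(OC)c(O[Si](C(C)C)(C(C)C)C(C)C)c(OC)c2)[C@@H](CO[Si](c2ccccc2)(c2ccccc2)C(C)(C)C)[C@H](CO[Si](C(C)C)(C(C)C)C(C)C)C1O | intermediate
16 | 4-bromo-2,6-dimethoxyphenol | COc1cc(Br)cc(OC)c1O | starting material
17 | lithium 4-lithio-2,6-dimethoxyphenolate (not isolated) | COc1cc([Li])cc(OC)c1O[Li] | intermediate
18 | (2R,3R,4R)-3-[(tert-butyldiphenylsilyloxy)methyl]-4-[3,5-dimethoxy-4-(triisopropylsilyloxy)phenyl]-1-(4-hydroxy-3,5-dimethoxyphenyl)-2-[(triisopropylsilyloxy)methyl]butane-1,4-diol (both C1 epimers, not isolated) | O[C@@H](c1cc(OC)c(O[Si](C(C)C)(C(C)C)C(C)C)c(OC)c1)[C@@H](CO[Si](c1ccccc1)(c1ccccc1)C(C)(C)C)[C@H](CO[Si](C(C)C)(C(C)C)C(C)C)C(O)c1cc(OC)c(O)c(OC)c1 | intermediate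
19 | p-quinone methide formed from 18 by loss of water at C1: 4-ylidene-2,6-dimethoxycyclohexa-2,5-dien-1-one carrying the chain of 18 with its three other stereocentres unchanged (not isolated) | O[C@@H](c1cc(OC)c(O[Si](C(C)C)(C(C)C)C(C)C)c(OC)c1)[C@@H](CO[Si](c1ccccc1)(c1ccccc1)C(C)(C)C)[C@H](CO[Si](C(C)C)(C(C)C)C(C)C)C=C1C=C(OC)C(=O)C(OC)=C1 | intermediate
20 | 4-[(2S,3R,4R,5R)-4-[(tert-butyldiphenylsilyloxy)methyl]-5-[3,5-dimethoxy-4-(triisopropylsilyloxy)phenyl]-3-[(triisopropylsilyloxy)methyl]oxolan-2-yl]-2,6-dimethoxyphenol (2,3-trans, 3,4-trans, 4,5-cis) | O1[C@@H](c2cc(OC)c(O[Si](C(C)C)(C(C)C)C(C)C)c(OC)c2)[C@@H](CO[Si](c2ccccc2)(c2ccccc2)C(C)(C)C)[C@H](CO[Si](C(C)C)(C(C)C)C(C)C)[C@H]1c1cc(OC)c(O)c(OC)c1 | intermediate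
21 | [(2S,3R,4R,5R)-2,5-bis(4-hydroxy-3,5-dimethoxyphenyl)oxolane-3,4-diyl]dimethanol (2,3-trans, 3,4-trans, 4,5-cis) | O1[C@@H](c2cc(OC)c(O)c(OC)c2)[C@@H](CO)[C@H](CO)[C@H]1c1cc(OC)c(O)c(OC)c1 | target

**Step count and risks**

Total step count: 10. Longest linear sequence: 9 steps (steps 2 to 10 from 3 and 4; equally steps 1 and 3 to 10 from 1).

Steps most likely to fail:

Step 9 (key step). The basic aryllithium may remove the proton at C3 next to the unmasked aldehyde instead of adding, which would epimerise C3 or expel silanolate. The bromine–lithium exchange on the lithium phenoxide may stay incomplete. In the acid stage the C5 carbinol may ionise as well, which would erode the 4,5-cis relationship.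

Step 3. Soft enolisation of the succinate imide may be slow, and the reversible aldol addition may give low conversion or eroded anti selectivity with this aldehyde. The fallback replaces the auxiliary by enamine catalysis. It sets out from aldehyde 2 and commercial tert-butyl 4-oxobutanoate. An L-proline-catalysed direct cross-aldol reaction (DMF, 4 °C, slow addition of the donor aldehyde) should give the anti-aldol aldehyde F1, which is reduced in the same flask with NaBH4. The sequence comes back to the route at diol 9.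

Step 7. C-alkylation with the silylated chloromethyl ether may be sluggish, O-alkylation of the enolate may compete, and excess base may expel silanolate from the product to give an α-methylene lactone. The fallback replaces alkylation by an aldol reaction. It sets out from lactone 12. Enolisation with LiN(i-Pr)2 at −78 °C and addition of gaseous monomeric formaldehyde should give the trans hydroxymethyl lactone F2 (attack anti to the C4 substituent). Silylation with i-Pr3SiCl and imidazole comes back to the route at compound 14.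

**Further compounds**
F1 | step 3 | tert-butyl (3S,4R)-4-[3,5-dimethoxy-4-(triisopropylsilyloxy)phenyl]-3-formyl-4-hydroxybutanoate | O[C@@H](c1cc(OC)c(O[Si](C(C)C)(C(C)C)C(C)C)c(OC)c1)[C@@H](C=O)CC(=O)OC(C)(C)C
F2 | step 7 | (3R,4R,5R)-4-[(tert-butyldiphenylsilyloxy)methyl]-5-[3,5-dimethoxy-4-(triisopropylsilyloxy)phenyl]-3-(hydroxymethyl)oxolan-2-one | O1[C@@H](c2cc(OC)c(O[Si](C(C)C)(C(C)C)C(C)C)c(OC)c2)[C@@H](CO[Si](c2ccccc2)(c2ccccc2)C(C)(C)C)[C@H](CO)C1=O
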